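Percent of the starting complex charged is the unit of the readings below, and I read it backwards, as f, the fraction of starting complex left: one minus both exchanged complexes.

| flask | starting complex | incoming ligand | remark | time |
|---|---|---|---|---|
| grey | 30 mM | 10 mM | run made earlier |  |
| green | 40 mM | 10 mM | run made earlier |  |
| dusk | 20 mM | 10.0 mM |  | 4.0 min |
| spring | 20 mM | 50.0 mM |  | 4.0 min |
| autumn | 20 mM | 24.0 mM |  | 4.0 min |

| run | time / min | complex with two exchanged / % | complex with one exchanged / % |
|---|---|---|---|
| grey | 0.167 | 0 | 1.3 |
| grey | 0.333 | 0.2 | 2.5 |
| grey | 0.667 | 0 | 5.0 |
| grey | 1.00 | 0 | 7.1 |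
| grey | 1.33 | 0.1 | 8.7 |
| grey | 2.00 | 0.3 | 11.1 |
| grey | 2.50 | 0.7 | 12.7 |
| green | 0.200 | 0 | 1.9 |
| green | 0.333 | 0.5 | 2.2 |
| green | 0.417 | 0 | 3.2 |
| green | 0.667 | 0.3 | 4.5 |
| green | 1.00 | 0.1 | 7.2 |
| green | 1.50 | 0 | 8.7 |
| green | 2.50 | 0 | 11.5 |

(readings scatter by 0.3 percentage points)

- the numbers in the tables scatter with a standard deviation of 0.3 percentage points
- a reading or a percentage of complex with one exchanged counts all its forms, free or not
- no earlier run changes the charge of incoming ligand; that part of a forecast is a guess

- which of these holds the largest part of the starting complex at the end of dusk (complex with two exchanged / complex with one exchanged / starting complex)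
- which of these holds the largest part of the starting complex at the end of spring (complex with two exchanged / complex with one exchanged / starting complex)
- which of these holds the largest part of the starting complex at the end of autumn (complex with two exchanged / complex with one exchanged / starting complex)
- how much complex with two exchanged is there at the end of autumn, in percent of the starting complex charged

So each reading became −ln f, which I divided by ligand charge and time: 5.75 L mol⁻¹ min⁻¹ in grey and 4.89 L mol⁻¹ min⁻¹ in green, both at 2.50 min. But within grey this ratio fell from 7.69 L mol⁻¹ min⁻¹ at 0.667 min, so I kept the latest readings. Their mean, 5.32 L mol⁻¹ min⁻¹, is my clearing constant S; S times the ligand charge is an averaged pseudo-first-order constant for the starting complex. Both runs charged 10 mM of ligand, though, so scaling −ln f with the charge was my guess. With it, f at 4.0 min came to 80.8 % in dusk, 34.5 % in spring and 60.0 % in autumn. I therefore expected starting complex to lead in dusk and autumn, and complex with one exchanged in spring. Complex with two exchanged read 0.7 % in grey and 0 % in green at the last time, with scatter 0.3 percentage points, and autumn has more ligand and a longer time than either run, so I drew no figure for autumn from these two readings.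

The forecast said starting complex for dusk, complex with one exchanged for spring, starting complex for autumn, and 4 % of complex with two exchanged in autumn. Its autumn kept 56 % of starting complex where mine kept 60.0 %. Its own caution was: “The ligand order remains an inference, since neither run varied the charge.”

The flasks gave starting complex in dusk, complex with one exchanged in spring, starting complex in autumn, and 0.338 % of complex with two exchanged in autumn, so the forecast's 4 % stood inside the margin.

    starting complex + incoming ligand ⇌ leaving ligand + complex with one exchanged (K = 47.0, k = 8.60 L mol⁻¹ min⁻¹)
    complex with one exchanged + incoming ligand ⇌ leaving ligand + complex with two exchanged (K = 3.20, k = 0.300 L mol⁻¹ min⁻¹)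
    incoming ligand ⇌ dormant form (K = 1.50, k = 0.110 min⁻¹)
    crystals ⇌ complex with one exchanged, rate k4*(cs4 - [complex with one exchanged]) while solid is left; crystals form when [complex with one exchanged] > cs4 (solubility = 5.80 mM, k = 3.30 min⁻¹)
    incoming ligand → decomposed reagent (k = 0.0470 min⁻¹)

Autumn kept 61 % of its starting complex, which gives 5.08 L mol⁻¹ min⁻¹ beside S of 5.32 L mol⁻¹ min⁻¹. The neighbouring flask is autumn charged with 96 mM of ligand. There S gave f as 13.0 %, and the flask kept 12 % of its starting complex, with complex with one exchanged holding 85.8 %.

The runs come from a simulation with made-up constants; the scatter is artificial.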